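The numbers are made up.

The ratio I carried through this flask was the rate of over-reaction over the rate of target formation; dissolved gas and catalyst stand in both rates and cancel from it.

    gas phase ⇌ dissolved gas, rate k1*(csat - [dissolved gas]) (k1 = 0.91 min⁻¹, csat = 200 mM)
    substrate + dissolved gas + catalyst → catalyst + target (k2 = 3.8 M⁻² min⁻¹)
    dissolved gas + catalyst + target → catalyst + over-reaction product (k3 = 0.71 M⁻² min⁻¹)
    crystals ⇌ target, rate k4*(cs4 - [target]) while solid is left; crystals form when [target] > cs4 (cs4 = 0.80 M, k4 = 11 min⁻¹)

substrate 2.0 M; gas phase 200 mM (held); catalyst 400 mM; time 30 min

1. how much target and crystals together there is at 30 min, in percent of the substrate charged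
2. concentration of dissolved gas in solution at 3.0 min, in percent of saturation
3. the change that raises the amount of target and crystals together at 30 min, in percent of the substrate charged most ("none" if none brings more than 2 percentage points) (ash / maple / larch / cedar / none)
4. amount of target and crystals together at 30 min, in percent of the substrate charged, after maple

- ash: doubling the transfer coefficient of step 1, all else as stated
- maple: doubling the dissolution coefficient of step 4, all else as stated
- larch: doubling the amount of catalyst, all else as stated
- cedar: doubling the saturation concentration of gas phase, all else as stated

- for target the crystals are counted in
- as a solid, counted per litre of solution: crystals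
- at the start none of the gas is dissolved
- run time (flask): 30 min

The fastest rung was the crystals: they answer within 0.0909 min, shorter than the other two times below, so I held [target] at 0.80 M while solid lasted. Next came the 0.23 min half-life of dissolved gas against target formation, shorter than the transfer time of 1.10 min, so I took [dissolved gas] as quasi-steady. That put it at 23.0 % of saturation on the full charge, and I expected about a quarter at 3.0 min.

Then came the gas transfer, which needs 11.0 min to deliver one substrate charge. That is shorter than the run, so it can deliver at most 273 % of the charge, more than the one turnover that substrate, the limiting reagent, needs.

The last rung was the ratio itself. With crystals present it equals a fixed concentration over [substrate], that concentration being the solubility divided by the selectivity factor 5.35. I call it the break-even substrate concentration, 0.149 M: above it target and crystals together grow, below it they shrink.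

Integrating from about 1.20 M of substrate gave 0.311 M of over-reaction product at break-even, hence a ceiling near 77.0 %. Reaching it takes 2.16 M of gas, which at half the full transfer rate means 23.8 min, earlier than the end. Afterwards, with gas near 80.0 % of saturation, the loss is 0.0364 M min⁻¹, so my own reckoning came to 65.6 %. Maple touches a rung already fast, so I expected y to stay put. Ash, larch and cedar hasten uptake in a flask that passes break-even anyway, so I chose none.

The forecast, a separate reckoning from mine, stood at 67 %, higher than my 65.6 %, with 25.8 %, best none and 67.1 % after maple, and it held that “Crystals persist throughout”.

The flask gave 67.1 %, 25.7 % of saturation at 3.0 min, best change none, and 67.1 % after maple. At 30.0 min its substrate stood at 1.12 % of the charge, under the break-even share of 7.47 %, with crystals at 27.2 %. In the flask with 1.0 M of catalyst, 0.149 M has the same value, catalyst having cancelled from it, and substrate had reached 0.017 % by 30.0 min, far under that share, with target and crystals together at 37.2 %. That flask held crystals at 0 % and over-reaction product at 62.8 %.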